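**Plan**

Labels: ring A = the phenol ring that carries the vinyl group; rings B and E = the two resorcinol-derived rings of the seven-membered ring (B is also the benzo ring of the dihydrobenzofuran); C-7/C-8 = the CH–CH unit of the seven-membered ring (C-7 bears the 4-hydroxyphenyl and ring E, C-8 bears rings A and B); C-7′/C-8′ = C-2/C-3 of the dihydrobenzofuran.
Cuts: (a) the ring A–vinyl bond (Heck), giving a 4-vinyl-2,3-diarylbenzofuran and an aryl bromide core; (b) in one oxidative event both the ring B–C-8′ bond and the O–C-7′ bond, opening the seven-membered ring and the dihydrofuran to a 1,1,2,2-tetraarylethane with an (E)-4-hydroxystyryl group on ring E; (c) the C-7–ring E bond (Friedel–Crafts), giving a ring A-fused 2,3-diaryl-2,3-dihydrobenzofuran and a protected resveratrol; (d) the C-8–C-7 bond of that dihydrobenzofuran (carbene C–H insertion).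
Forward: ring A dihydrobenzofuran → ring-opening arylation attaches ring E with its styryl arm → anodic biomimetic (3+2) annulation closes the seven-membered ring and the trans-dihydrofuran together → Heck reaction adds the benzofuran half → debenzylation.
Enabling feature: the para-hydroxystyryl group on ring E (oxidation of its phenol puts spin and positive charge on C-8′) lies seven ring atoms from the ring B C–H carbon that is ortho to one OH and para to the other, and that ortho OH then closes onto the quinone methide at C-7′; this is the 8–10′ C–C coupling and 7–O closure by which resveratrol is thought to give ε-viniferin units, here run inside one molecule with no auxiliary group.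
Stereochemistry: C-8 from the chiral rhodium catalyst in the C–H insertion; C-7 by 1,2-induction in the Friedel–Crafts step; C-8′ by allylic strain on ring E and C-7′ by thermodynamic trans closure, both in the key step.

Key step: step 10

Assumption: Rh2(R-PTAD)4 is taken to give the (3R)-dihydrobenzofuran in step 6; if the sense of induction is the opposite, the mirror-image catalyst Rh2(S-PTAD)4 is used.
Abbreviations: Bn = benzyl, TIPS = triisopropylsilyl, HFIP = 1,1,1,3,3,3-hexafluoropropan-2-ol, RVC = reticulated vitreous carbon.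

Step 1
Reactants: 1 5-bromobenzene-1,3-diol
Product: 2 1-bromo-3,5-bis(triisopropylsilyloxy)benzene
Conditions: TIPSCl (2.3 equiv), imidazole (5 equiv), DMF, rt
Reagents that add atoms: chlorotriisopropylsilane CC(C)[Si](Cl)(C(C)C)C(C)C
Why: Standard silyl ether formation on phenols; the TIPS ethers should survive the Grignard, hydrazine and acid steps and can be removed by fluoride while benzyl ethers stay.

Step 2
Reactants: 3 5-bromo-2-hydroxybenzaldehyde; 4 1-(benzyloxy)-4-(chloromethyl)benzene
Product: 5 2-{[4-(benzyloxy)benzyl]oxy}-5-bromobenzaldehyde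
Conditions: K2CO3, DMF, 60 °C
Reagents that add atoms: none
Why: Williamson ether synthesis with a reactive benzylic chloride, which installs the O–CH2–aryl C–H bonds that step 6 functionalises.

Step 3
Reactants: 5 2-{[4-(benzyloxy)benzyl]oxy}-5-bromobenzaldehyde; 2 1-bromo-3,5-bis(triisopropylsilyloxy)benzene
Product: 7 rac-(2-{[4-(benzyloxy)benzyl]oxy}-5-bromophenyl)[3,5-bis(triisopropylsilyloxy)phenyl]methanol, via arylmagnesium bromide 6 (not isolated)
Conditions: 2, Mg turnings, THF, 45 °C; then 5, −20 °C to rt; aq NH4Cl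
Reagents that add atoms: none
Why: Grignard addition to the aldehyde, which should be much faster than halogen–magnesium exchange at the aryl bromide of 5; the carbinol centre is oxidised away in the next step.

Step 4
Reactants: 7 rac-(2-{[4-(benzyloxy)benzyl]oxy}-5-bromophenyl)[3,5-bis(triisopropylsilyloxy)phenyl]methanol
Product: 8 (2-{[4-(benzyloxy)benzyl]oxy}-5-bromophenyl)[3,5-bis(triisopropylsilyloxy)phenyl]methanone
Conditions: MnO2 (15 equiv), CH2Cl2, rt
Reagents that add atoms: none
Why: MnO2 oxidation of a doubly benzylic alcohol to the benzophenone, which leaves silyl ethers, benzyl ethers and the aryl bromide untouched.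

Step 5
Reactants: 8 (2-{[4-(benzyloxy)benzyl]oxy}-5-bromophenyl)[3,5-bis(triisopropylsilyloxy)phenyl]methanone
Product: 9 hydrazone of ketone 8 (E/Z mixture)
Conditions: N2H4·H2O (10 equiv), AcOH (cat.), EtOH, 80 °C
Reagents that add atoms: hydrazine NN
Why: Acid-catalysed hydrazone condensation, the excess of hydrazine suppressing azine formation with this hindered 2-alkoxybenzophenone.

Step 6
Reactants: 9 hydrazone of ketone 8
Product: 11 (2S,3R)-2-[4-(benzyloxy)phenyl]-5-bromo-3-[3,5-bis(triisopropylsilyloxy)phenyl]-2,3-dihydro-1-benzofuran (2,3-cis), via diaryldiazomethane 10 (not isolated)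
Conditions: MnO2 (8 equiv), CH2Cl2, 0 °C, filter; then Rh2(R-PTAD)4 (dirhodium tetrakis[(R)-(1-adamantyl)(phthalimido)acetate], 1 mol %), CH2Cl2, 0 °C to rt
Reagents that add atoms: none
Why: Hydrazone oxidation gives a donor/donor diazo compound whose rhodium carbene undergoes enantioselective intramolecular 1,5 C–H insertion into the benzylic O–CH2 bond, the chiral carboxylate ligands setting C-3 (the later C-8) and the concerted insertion giving the 2,3-cis ring, whose C-2 configuration is erased in step 8.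

Step 7
Reactants: 12 1,3-bis(benzyloxy)-5-bromobenzene; 13 4-ethenylphenyl acetate
Product: 14 4-{(E)-2-[3,5-bis(benzyloxy)phenyl]ethenyl}phenyl acetate
Conditions: Pd(OAc)2 (2 mol %), P(o-tol)3 (5 mol %), Et3N, DMF, 100 °C
Reagents that add atoms: none
Why: Mizoroki–Heck reaction of an aryl bromide with a styrene, which gives the E-stilbene through syn-insertion and syn-β-hydride elimination and tolerates the aryl acetate.

Step 8
Reactants: 11 (2S,3R)-2-[4-(benzyloxy)phenyl]-5-bromo-3-[3,5-bis(triisopropylsilyloxy)phenyl]-2,3-dihydro-1-benzofuran; 14 4-{(E)-2-[3,5-bis(benzyloxy)phenyl]ethenyl}phenyl acetate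
Product: 15 (7S,8R)-tetraarylethane phenol (ring A OH free; ring B bis-TIPS ether; 4-acetoxystyryl on ring E; full name in the compound list)
Conditions: 14 (2 equiv), TfOH (10 mol %), CH2Cl2/HFIP 4:1, −20 to 0 °C
Reagents that add atoms: none
Why: Friedel–Crafts alkylation in which acid ionises the benzylic C-2–O bond of 11 to a 4-benzyloxybenzyl cation (freeing the ring A phenol) that is captured by the most nucleophilic carbon of 14 (para to one benzyloxy group, ortho to the other, next to the styryl arm, the acetate keeping the alkene unreactive); with H-8 eclipsing the cation plane and ring A perpendicular, the arene is expected to add anti to ring A and its departing oxygen (open-chain 1,2-induction) to give the (7S,8R) isomer.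

Step 9
Reactants: 15 (7S,8R)-tetraarylethane phenol
Product: 17 5-[(1R,2S)-2-[4-(benzyloxy)phenyl]-2-{2,4-bis(benzyloxy)-6-[(E)-2-(4-hydroxyphenyl)ethenyl]phenyl}-1-(5-bromo-2-hydroxyphenyl)ethyl]benzene-1,3-diol, via desacetyl bis-TIPS ether 16 (not isolated)
Conditions: K2CO3 (0.3 equiv), MeOH/THF, rt; then TBAF (2.5 equiv), 0 °C; degassed aq NH4Cl
Reagents that add atoms: none
Why: Methanolysis of the aryl acetate followed by fluoride cleavage of the two aryl silyl ethers (standard deprotections) frees the 4-hydroxystyryl phenol and the ring B resorcinol needed for the key step while the benzyl ethers stay.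

Step 10
Reactants: 17 5-[(1R,2S)-2-[4-(benzyloxy)phenyl]-2-{2,4-bis(benzyloxy)-6-[(E)-2-(4-hydroxyphenyl)ethenyl]phenyl}-1-(5-bromo-2-hydroxyphenyl)ethyl]benzene-1,3-diol
Product: 18 (7S,8R,7′S,8′S)-core bromotriphenol (seven-membered ring and trans-dihydrobenzofuran closed; full name in the compound list)
Conditions: undivided cell, RVC anode, Pt cathode, constant current, 2.1 F/mol; Bu4NPF6 (0.1 M), 2,6-lutidine (2 equiv), CH2Cl2/HFIP 4:1, 2 mM, 0 °C, Ar
Reagents that add atoms: none
Why: Proposed new method: anodic oxidation removes one electron and one proton from the 4-hydroxystyryl phenol, the most easily oxidised group of 17, and the phenoxyl radical, whose spin sits on C-8′, either adds directly to ring B or is oxidised further to the quinone-methide cation, so that C-8′ bonds to the ring B carbon ortho to one OH and para to the other, after which the para-quinone methide left at C-7′ is trapped by the neighbouring ring B hydroxyl. The closest known reaction types are the oxidative dimerisation of resveratrol to ε-viniferin, anodic phenol–arene cross-coupling in HFIP and anodic phenol–alkene (3+2) cycloaddition; new here is that the partner is a non-conjugated resorcinol delivered intramolecularly through a seven-membered ring. The seven-membered ring closes by 7-exo-trig C–C bond formation and the dihydrofuran by 5-exo-trig oxa-1,6-addition to the quinone methide. C-8′ is controlled by allylic 1,3-strain on ring E, which holds H-7 in the ring plane beside the benzyloxy group and the styryl H-8′ syn to C-7, so that ring B, carried by C-8, should add to the alkene face on its own side and leave H-8′ trans to H-7; C-7′ is set trans to C-8′ by the reversible, thermodynamically controlled oxa-Michael closure. The step needs chemoselective oxidation (the conjugated phenol is expected to oxidise at a clearly lower potential than the resorcinol, the bromophenol and the benzyl aryl ethers, and the charge is limited to two electrons), regioselectivity for C-8′ (only this carbon gives a seven-membered ring) and suppression of intermolecular dimerisation (high dilution and the crowded ortho-substituted styrene).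

Step 11
Reactants: 18 (7S,8R,7′S,8′S)-core bromotriphenol
Product: 19 (7S,8R,7′S,8′S)-core bromide hexabenzyl ether (full name in the compound list)
Conditions: BnBr (4 equiv), K2CO3, DMF, 40 °C
Reagents that add atoms: benzyl bromide BrCc1ccccc1
Why: Williamson benzylation of the three phenols, which unifies the protecting groups and removes free phenols before the palladium-catalysed coupling.

Step 12
Reactants: 20 methyl 3-(benzyloxy)-5-hydroxybenzoate; 21 1-[3,5-bis(benzyloxy)phenyl]-2-bromoethan-1-one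
Product: 22 methyl 3-(benzyloxy)-5-{2-[3,5-bis(benzyloxy)phenyl]-2-oxoethoxy}benzoate
Conditions: K2CO3, acetone, rt
Reagents that add atoms: none
Why: Williamson alkylation of the phenol with an α-bromoketone gives the α-aryloxy ketone needed for benzofuran formation.

Step 13
Reactants: 22 methyl 3-(benzyloxy)-5-{2-[3,5-bis(benzyloxy)phenyl]-2-oxoethoxy}benzoate
Product: 23 methyl 6-(benzyloxy)-3-[3,5-bis(benzyloxy)phenyl]-1-benzofuran-4-carboxylate
Conditions: Bi(OTf)3 (10 mol %), 1,2-dichloroethane, 60 °C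
Reagents that add atoms: none
Why: Lewis-acid cyclodehydration of an α-aryloxy ketone (intramolecular Friedel–Crafts hydroxyalkylation then dehydration) gives the 3-arylbenzofuran, ring closure being expected para to the benzyloxy group and therefore next to the ester.

Step 14
Reactants: 23 methyl 6-(benzyloxy)-3-[3,5-bis(benzyloxy)phenyl]-1-benzofuran-4-carboxylate; 24 1-(benzyloxy)-4-bromobenzene
Product: 25 methyl 6-(benzyloxy)-2-[4-(benzyloxy)phenyl]-3-[3,5-bis(benzyloxy)phenyl]-1-benzofuran-4-carboxylate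
Conditions: Pd(OAc)2 (5 mol %), PCy3·HBF4 (10 mol %), PivOH (30 mol %), K2CO3, DMA, 110 °C
Reagents that add atoms: none
Why: Palladium-catalysed direct C-2 arylation of the benzofuran by concerted metalation–deprotonation, C-2 being the only heteroaryl C–H bond.

Step 15
Reactants: 25 methyl 6-(benzyloxy)-2-[4-(benzyloxy)phenyl]-3-[3,5-bis(benzyloxy)phenyl]-1-benzofuran-4-carboxylate
Product: 26 {6-(benzyloxy)-2-[4-(benzyloxy)phenyl]-3-[3,5-bis(benzyloxy)phenyl]-1-benzofuran-4-yl}methanol
Conditions: LiAlH4, THF, 0 °C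
Reagents that add atoms: none
Why: Hydride reduction of the ester to the primary alcohol, to which benzyl ethers and the benzofuran are inert.

Step 16
Reactants: 26 {6-(benzyloxy)-2-[4-(benzyloxy)phenyl]-3-[3,5-bis(benzyloxy)phenyl]-1-benzofuran-4-yl}methanol
Product: 27 6-(benzyloxy)-2-[4-(benzyloxy)phenyl]-3-[3,5-bis(benzyloxy)phenyl]-1-benzofuran-4-carbaldehyde
Conditions: MnO2, CH2Cl2, rt
Reagents that add atoms: none
Why: MnO2 oxidation of a benzylic alcohol stops at the aldehyde.

Step 17
Reactants: 27 6-(benzyloxy)-2-[4-(benzyloxy)phenyl]-3-[3,5-bis(benzyloxy)phenyl]-1-benzofuran-4-carbaldehyde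
Product: 28 6-(benzyloxy)-2-[4-(benzyloxy)phenyl]-3-[3,5-bis(benzyloxy)phenyl]-4-ethenyl-1-benzofuran
Conditions: Ph3PCH3Br, KOtBu, THF, 0 °C to rt
Reagents that add atoms: methyltriphenylphosphonium bromide C[P+](c1ccccc1)(c1ccccc1)c1ccccc1.[Br-]
Why: Wittig methylenation of the aryl aldehyde gives the vinyl arene.

Step 18
Reactants: 19 (7S,8R,7′S,8′S)-core bromide hexabenzyl ether; 28 6-(benzyloxy)-2-[4-(benzyloxy)phenyl]-3-[3,5-bis(benzyloxy)phenyl]-4-ethenyl-1-benzofuran
Product: 29 deca-O-benzyl ether of the target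
Conditions: Pd2(dba)3 (3 mol %), P(t-Bu)3·HBF4 (12 mol %), Cy2NMe, 1,4-dioxane, 90 °C
Reagents that add atoms: none
Why: Mizoroki–Heck coupling of the aryl bromide (para to a benzyloxy group, hence the electron-rich bulky phosphine) with the vinylbenzofuran forms the E-stilbene link by syn-insertion and syn-β-hydride elimination and touches no stereocentre.

Step 19
Reactants: 29 deca-O-benzyl ether of the target
Product: 30 target CNP0339094.1
Conditions: BCl3 (30 equiv), pentamethylbenzene (40 equiv), CH2Cl2, −78 to −50 °C; MeOH quench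
Reagents that add atoms: none
Why: Lewis-acid debenzylation with BCl3 and pentamethylbenzene as a non-basic benzyl-cation scavenger cleaves all ten aryl benzyl ethers without reducing the stilbene, the low temperature being meant to keep the dihydrobenzofuran and the alkene intact.

**Compound list**

1 | 5-bromobenzene-1,3-diol | Oc1cc(O)cc(Br)c1 | starting material
2 | 1-bromo-3,5-bis(triisopropylsilyloxy)benzene | CC(C)[Si](Oc1cc(Br)cc(O[Si](C(C)C)(C(C)C)C(C)C)c1)(C(C)C)C(C)C | intermediate
3 | 5-bromo-2-hydroxybenzaldehyde | O=Cc1cc(Br)ccc1O | starting material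
4 | 1-(benzyloxy)-4-(chloromethyl)benzene | ClCc1ccc(OCc2ccccc2)cc1 | starting material
5 | 2-{[4-(benzyloxy)benzyl]oxy}-5-bromobenzaldehyde | O=Cc1cc(Br)ccc1OCc1ccc(OCc2ccccc2)cc1 | intermediate
6 | [3,5-bis(triisopropylsilyloxy)phenyl]magnesium bromide (not isolated) | Br[Mg]c1cc(O[Si](C(C)C)(C(C)C)C(C)C)cc(O[Si](C(C)C)(C(C)C)C(C)C)c1 | intermediate
7 | rac-(2-{[4-(benzyloxy)benzyl]oxy}-5-bromophenyl)[3,5-bis(triisopropylsilyloxy)phenyl]methanol | OC(c1cc(Br)ccc1OCc1ccc(OCc2ccccc2)cc1)c1cc(O[Si](C(C)C)(C(C)C)C(C)C)cc(O[Si](C(C)C)(C(C)C)C(C)C)c1 | intermediate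
8 | (2-{[4-(benzyloxy)benzyl]oxy}-5-bromophenyl)[3,5-bis(triisopropylsilyloxy)phenyl]methanone | O=C(c1cc(Br)ccc1OCc1ccc(OCc2ccccc2)cc1)c1cc(O[Si](C(C)C)(C(C)C)C(C)C)cc(O[Si](C(C)C)(C(C)C)C(C)C)c1 | intermediate
9 | hydrazone of ketone 8 (E/Z mixture) | NN=C(c1cc(Br)ccc1OCc1ccc(OCc2ccccc2)cc1)c1cc(O[Si](C(C)C)(C(C)C)C(C)C)cc(O[Si](C(C)C)(C(C)C)C(C)C)c1 | intermediate
10 | 1-{[4-(benzyloxy)benzyl]oxy}-4-bromo-2-{diazo[3,5-bis(triisopropylsilyloxy)phenyl]methyl}benzene (not isolated) | [N-]=[N+]=C(c1cc(Br)ccc1OCc1ccc(OCc2ccccc2)cc1)c1cc(O[Si](C(C)C)(C(C)C)C(C)C)cc(O[Si](C(C)C)(C(C)C)C(C)C)c1 | intermediate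
11 | (2S,3R)-2-[4-(benzyloxy)phenyl]-5-bromo-3-[3,5-bis(triisopropylsilyloxy)phenyl]-2,3-dihydro-1-benzofuran (2,3-cis) | Brc1ccc2c(c1)[C@@H](c1cc(O[Si](C(C)C)(C(C)C)C(C)C)cc(O[Si](C(C)C)(C(C)C)C(C)C)c1)[C@@H](c1ccc(OCc3ccccc3)cc1)O2 | intermediate
12 | 1,3-bis(benzyloxy)-5-bromobenzene | Brc1cc(OCc2ccccc2)cc(OCc2ccccc2)c1 | starting material
13 | 4-ethenylphenyl acetate | C=Cc1ccc(OC(C)=O)cc1 | starting material
14 | 4-{(E)-2-[3,5-bis(benzyloxy)phenyl]ethenyl}phenyl acetate | CC(=O)Oc1ccc(/C=C/c2cc(OCc3ccccc3)cc(OCc3ccccc3)c2)cc1 | intermediate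
15 | 4-[(E)-2-{3,5-bis(benzyloxy)-2-[(1S,2R)-1-[4-(benzyloxy)phenyl]-2-(5-bromo-2-hydroxyphenyl)-2-[3,5-bis(triisopropylsilyloxy)phenyl]ethyl]phenyl}ethenyl]phenyl acetate (C-7 S, C-8 R) | Brc1ccc(O)c([C@@H](c2cc(O[Si](C(C)C)(C(C)C)C(C)C)cc(O[Si](C(C)C)(C(C)C)C(C)C)c2)[C@@H](c2ccc(OCc3ccccc3)cc2)c2c(OCc3ccccc3)cc(OCc3ccccc3)cc2/C=C/c2ccc(OC(C)=O)cc2)c1 | intermediate
16 | 4-bromo-2-[(1R,2S)-2-[4-(benzyloxy)phenyl]-2-{2,4-bis(benzyloxy)-6-[(E)-2-(4-hydroxyphenyl)ethenyl]phenyl}-1-[3,5-bis(triisopropylsilyloxy)phenyl]ethyl]phenol (not isolated) | Brc1ccc(O)c([C@@H](c2cc(O[Si](C(C)C)(C(C)C)C(C)C)cc(O[Si](C(C)C)(C(C)C)C(C)C)c2)[C@@H](c2ccc(OCc3ccccc3)cc2)c2c(OCc3ccccc3)cc(OCc3ccccc3)cc2/C=C/c2ccc(O)cc2)c1 | intermediate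
17 | 5-[(1R,2S)-2-[4-(benzyloxy)phenyl]-2-{2,4-bis(benzyloxy)-6-[(E)-2-(4-hydroxyphenyl)ethenyl]phenyl}-1-(5-bromo-2-hydroxyphenyl)ethyl]benzene-1,3-diol (C-8 R, C-7 S) | Brc1ccc(O)c([C@@H](c2cc(O)cc(O)c2)[C@@H](c2ccc(OCc3ccccc3)cc2)c2c(OCc3ccccc3)cc(OCc3ccccc3)cc2/C=C/c2ccc(O)cc2)c1 | intermediate
18 | core bromotriphenol: seven-membered ring fused to rings B and E and to a trans-2,3-dihydrobenzofuran on ring B; C-8 (R) bears 5-bromo-2-hydroxyphenyl (ring A), C-7 (S) bears 4-(benzyloxy)phenyl, C-8′ (S) joins rings B and E, C-7′ (S) bears 4-hydroxyphenyl and the ring oxygen; ring E 3,5-bis(benzyloxy), ring B one free OH | Brc1ccc(O)c([C@H]5c6cc(O)cc7c6[C@H](c6cc(OCc8ccccc8)cc(OCc8ccccc8)c6[C@@H]5c5ccc(OCc8ccccc8)cc5)[C@@H](c5ccc(O)cc5)O7)c1 | intermediate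
19 | hexabenzyl ether of the core bromide: as 18 with the ring A OH, the ring B OH and the 4-hydroxyphenyl OH benzylated (7S,8R,7′S,8′S) | Brc1ccc(OCc2ccccc2)c([C@H]5c6cc(OCc8ccccc8)cc7c6[C@H](c6cc(OCc8ccccc8)cc(OCc8ccccc8)c6[C@@H]5c5ccc(OCc8ccccc8)cc5)[C@@H](c5ccc(OCc8ccccc8)cc5)O7)c1 | intermediate
20 | methyl 3-(benzyloxy)-5-hydroxybenzoate | COC(=O)c1cc(O)cc(OCc2ccccc2)c1 | starting material
21 | 1-[3,5-bis(benzyloxy)phenyl]-2-bromoethan-1-one | O=C(CBr)c1cc(OCc2ccccc2)cc(OCc2ccccc2)c1 | starting material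
22 | methyl 3-(benzyloxy)-5-{2-[3,5-bis(benzyloxy)phenyl]-2-oxoethoxy}benzoate | COC(=O)c1cc(OCC(=O)c2cc(OCc3ccccc3)cc(OCc3ccccc3)c2)cc(OCc2ccccc2)c1 | intermediate
23 | methyl 6-(benzyloxy)-3-[3,5-bis(benzyloxy)phenyl]-1-benzofuran-4-carboxylate | COC(=O)c1cc(OCc2ccccc2)cc2occ(-c3cc(OCc4ccccc4)cc(OCc4ccccc4)c3)c12 | intermediate
24 | 1-(benzyloxy)-4-bromobenzene | Brc1ccc(OCc2ccccc2)cc1 | starting material
25 | methyl 6-(benzyloxy)-2-[4-(benzyloxy)phenyl]-3-[3,5-bis(benzyloxy)phenyl]-1-benzofuran-4-carboxylate | COC(=O)c1cc(OCc2ccccc2)cc2oc(-c3ccc(OCc4ccccc4)cc3)c(-c3cc(OCc4ccccc4)cc(OCc4ccccc4)c3)c12 | intermediate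
26 | {6-(benzyloxy)-2-[4-(benzyloxy)phenyl]-3-[3,5-bis(benzyloxy)phenyl]-1-benzofuran-4-yl}methanol | OCc1cc(OCc2ccccc2)cc2oc(-c3ccc(OCc4ccccc4)cc3)c(-c3cc(OCc4ccccc4)cc(OCc4ccccc4)c3)c12 | intermediate
27 | 6-(benzyloxy)-2-[4-(benzyloxy)phenyl]-3-[3,5-bis(benzyloxy)phenyl]-1-benzofuran-4-carbaldehyde | O=Cc1cc(OCc2ccccc2)cc2oc(-c3ccc(OCc4ccccc4)cc3)c(-c3cc(OCc4ccccc4)cc(OCc4ccccc4)c3)c12 | intermediate
28 | 6-(benzyloxy)-2-[4-(benzyloxy)phenyl]-3-[3,5-bis(benzyloxy)phenyl]-4-ethenyl-1-benzofuran | C=Cc1cc(OCc2ccccc2)cc2oc(-c3ccc(OCc4ccccc4)cc3)c(-c3cc(OCc4ccccc4)cc(OCc4ccccc4)c3)c12 | intermediate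
29 | deca-O-benzyl ether of the target (7S,8R,7′S,8′S; E-alkene) | O(Cc8ccccc8)c1ccc(-c2oc3cc(OCc8ccccc8)cc(/C=C/c4ccc(OCc8ccccc8)c([C@H]5c6cc(OCc8ccccc8)cc7c6[C@H](c6cc(OCc8ccccc8)cc(OCc8ccccc8)c6[C@@H]5c5ccc(OCc8ccccc8)cc5)[C@@H](c5ccc(OCc8ccccc8)cc5)O7)c4)c3c2-c2cc(OCc8ccccc8)cc(OCc8ccccc8)c2)cc1 | intermediate
30 | target CNP0339094.1: 2-(4-hydroxyphenyl)-3-(3,5-dihydroxyphenyl)-6-hydroxy-1-benzofuran joined at C-4 through an (E)-ethene to ring A (para to its OH), ring A carrying ortho to its OH the C-8 (R) of the seven-membered ring core with C-7 (S), C-8′ (S), C-7′ (S) and ten free OH groups | Oc1ccc(-c2oc3cc(O)cc(/C=C/c4ccc(O)c([C@H]5c6cc(O)cc7c6[C@H](c6cc(O)cc(O)c6[C@@H]5c5ccc(O)cc5)[C@@H](c5ccc(O)cc5)O7)c4)c3c2-c2cc(O)cc(O)c2)cc1 | target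

Total steps: 19. Longest linear sequence: 11 steps (steps 2, 3, 4, 5, 6, 8, 9, 10, 11, 18, 19).

**Steps most likely to fail**

Step 10 (proposed new method). The phenoxyl radical may couple between molecules, or be over-oxidised, faster than the seven-membered ring closes, and the facial selectivity at C-8′ may be poor. The fallback uses known reaction types only, sets out from 17 and comes back at 18. OsO4-catalysed dihydroxylation of the stilbene with N-methylmorpholine N-oxide in acetone/water gives the syn-diol F1. TsOH·H2O in toluene/HFIP at 50 °C should then convert the glycol, through the 4-hydroxybenzyl cation and its enol, into the benzyl ketone F2 with the carbonyl at C-8′. Friedel–Crafts cyclodehydration of ring B onto this ketone in the same pot gives the seven-membered triarylethylene F3, and acid-catalysed addition of the ring B phenol across the styrene (proton to C-8′, cation at C-7′) closes the trans-dihydrobenzofuran 18. The C–C bond is thus made by polar carbonyl chemistry rather than by oxidation of the phenol, and C-8′ is set by thermodynamically controlled protonation.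

Step 8. Arylation of the benzylic cation may show poor facial selectivity and give the C-7 epimer, the arene may react at the carbon between its two benzyloxy groups, and reversible proton loss from the cation could erode C-8. The fallback sets out from the crude product of step 8 and comes back at 15. The separated C-7 epimer F4 is treated with DDQ in CH2Cl2 at 0 °C, which removes the doubly benzylic hydride at C-7; the ring A phenol traps the cation to give the 2,2-diaryl-2,3-dihydrobenzofuran F5. Ionic hydrogenation (Et3SiH, TFA, CH2Cl2, −40 °C) re-opens F5 to the diaryl cation and delivers hydride. Because hydride now adds to a cation that already carries ring E, the facial bias that gave the wrong epimer in the arylation should give 15, so C-7 is set by reduction instead of arylation.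

Step 19. The ten-fold Lewis-acid debenzylation may open the dihydrobenzofuran or protonate the stilbene and cyclise a neighbouring ring onto it (a vitisin A to vitisin D type isomerisation), or stay incomplete. The fallback sets out from 18 and 28 and comes back at 30. Each half is debenzylated separately with BCl3 and pentamethylbenzene at −78 °C before the stilbene exists: 18, which has only three benzyl ethers and no alkene, gives the hexaphenol bromide F6, and 28 gives the tetraphenolic vinylbenzofuran F7. The unprotected halves are then joined by a Heck reaction (Pd(OAc)2, P(o-tol)3, Et3N, DMF, 100 °C) as the last step, so the finished stilbene never meets a Lewis acid.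

**Further compounds**

F1 | step 10 | syn-7′,8′-diol of 17 (mixture of the two syn diastereomers) | Brc1ccc(O)c([C@@H](c2cc(O)cc(O)c2)[C@@H](c2ccc(OCc3ccccc3)cc2)c2c(OCc3ccccc3)cc(OCc3ccccc3)cc2C(O)C(O)c2ccc(O)cc2)c1
F2 | step 10 | benzyl ketone with the carbonyl at C-8′ (1-aryl-2-(4-hydroxyphenyl)ethanone on ring E) | Brc1ccc(O)c([C@@H](c2cc(O)cc(O)c2)[C@@H](c2ccc(OCc3ccccc3)cc2)c2c(OCc3ccccc3)cc(OCc3ccccc3)cc2C(=O)Cc2ccc(O)cc2)c1
F3 | step 10 | seven-membered triarylethylene with exocyclic C-8′=C-7′ double bond (alkene geometry not fixed) | Brc1ccc(O)c([C@H]5c6cc(O)cc(O)c6C(=Cc6ccc(O)cc6)c6cc(OCc8ccccc8)cc(OCc8ccccc8)c6[C@@H]5c5ccc(OCc8ccccc8)cc5)c1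
F4 | step 8 | C-7 epimer of 15 (7R,8R) | Brc1ccc(O)c([C@@H](c2cc(O[Si](C(C)C)(C(C)C)C(C)C)cc(O[Si](C(C)C)(C(C)C)C(C)C)c2)[C@H](c2ccc(OCc3ccccc3)cc2)c2c(OCc3ccccc3)cc(OCc3ccccc3)cc2/C=C/c2ccc(OC(C)=O)cc2)c1
F5 | step 8 | (3R)-2,2-diaryl-5-bromo-3-[3,5-bis(triisopropylsilyloxy)phenyl]-2,3-dihydro-1-benzofuran carrying 4-(benzyloxy)phenyl and the ring E aryl on C-2 (either C-2 epimer serves) | Brc1ccc2c(c1)[C@@H](c1cc(O[Si](C(C)C)(C(C)C)C(C)C)cc(O[Si](C(C)C)(C(C)C)C(C)C)c1)C(c1ccc(OCc3ccccc3)cc1)(c1c(OCc3ccccc3)cc(OCc3ccccc3)cc1/C=C/c1ccc(OC(C)=O)cc1)O2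
F6 | step 19 | hexaphenol core bromide (18 without its three benzyl groups) | Brc1ccc(O)c([C@H]5c6cc(O)cc7c6[C@H](c6cc(O)cc(O)c6[C@@H]5c5ccc(O)cc5)[C@@H](c5ccc(O)cc5)O7)c1
F7 | step 19 | 5-[4-ethenyl-6-hydroxy-2-(4-hydroxyphenyl)-1-benzofuran-3-yl]benzene-1,3-diol | C=Cc1cc(O)cc2oc(-c3ccc(O)cc3)c(-c3cc(O)cc(O)c3)c12
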